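**Retrosynthetic overview**
The target is biochanin A joined through C8 to C3' of acacetin. The strategy rests on flavone ring B, a 1,3,4-trisubstituted anisole: the C4' methoxy group is ortho to the C3'–C8 biaryl bond and para to C1', the carbon that carries flavone C2.
Last disconnections: the four O-benzyl ethers, then the flavone pyranone ring (cyclodehydration), then the 1,3-diketone (Claisen condensation of a ring-B methyl benzoate with dibenzylated phloroacetophenone).
Key disconnection: ring B at C2'–C3' and C4'–C5', giving the 8-(methoxyethynyl)isoflavone and methyl coumalate ([4+2] cycloaddition, then loss of CO2); the ester carbon becomes flavone C2.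
The ynol ether comes from 8-iodo-5,7-di-O-benzylbiochanin A and methoxyethynylzinc chloride (from trichloroethylene and methanol) by Negishi coupling.
Ring order: the isoflavone rings are bought; ring B is formed in step 5 and the flavone pyranone ring in step 8, with flavone ring A arriving in the acetophenone.

Key step: step 5

Assumption: the target SMILES has no stereodescriptor, so the C8–C3' biaryl axis is treated as configurationally undefined and no atroposelective step is planned.

**Step 1**
Reactants: 1 biochanin A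
Product: 2 5,7-bis(benzyloxy)-3-(4-methoxyphenyl)-4H-chromen-4-one
Conditions: BnBr (3 equiv), K2CO3 (4 equiv), n-Bu4NI (cat.), dry DMF, 70 °C
Reagents that add atoms: benzyl bromide, BrCc1ccccc1
Why: Williamson ether synthesis in which the acidic 7-OH reacts first and the hydrogen-bonded 5-OH follows with excess halide, iodide catalysis and heat, while the absence of hydroxide keeps the 2-unsubstituted chromone closed.

**Step 2**
Reactants: 2 5,7-bis(benzyloxy)-3-(4-methoxyphenyl)-4H-chromen-4-one
Product: 3 5,7-bis(benzyloxy)-8-iodo-3-(4-methoxyphenyl)-4H-chromen-4-one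
Conditions: NIS (1.05 equiv), TFA (0.3 equiv), MeCN/CH2Cl2, 0 °C → rt, dark
Reagents that add atoms: N-iodosuccinimide, O=C1CCC(=O)N1I
Why: Electrophilic aromatic iodination, which in fully O-alkylated 5,7-dioxygenated (iso)flavones goes to C8 (para to the 5-oxygen, flanked by one benzyloxy group) and not to the doubly flanked C6, and one equivalent of reagent should spare the less activated 4-methoxyphenyl ring.

**Step 3**
Reactants: 4 trichloroethylene
Product: 5 (E)-1,2-dichloro-1-methoxyethene
Conditions: MeOH, KH (1.1 equiv), THF, 0 °C; then 4, −50 °C → rt; fractional distillation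
Reagents that add atoms: methanol, CO
Why: Base-induced dehydrochlorination of trichloroethylene to dichloroacetylene followed by anti addition of methoxide/methanol gives the E dichlorovinyl ether, the standard entry to metalated alkynyl ethers.

**Step 4**
Reactants: 5 (E)-1,2-dichloro-1-methoxyethene, 3 5,7-bis(benzyloxy)-8-iodo-3-(4-methoxyphenyl)-4H-chromen-4-one
Product: 8 5,7-bis(benzyloxy)-8-(methoxyethynyl)-3-(4-methoxyphenyl)-4H-chromen-4-one, via lithium methoxyacetylide 6 (not isolated), via methoxyethynylzinc chloride 7 (not isolated)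
Conditions: 5 (3 equiv), n-BuLi (6.3 equiv), THF, −78 → −40 °C; ZnCl2 (3.5 equiv), −78 → 0 °C; then 3, Pd(PPh3)4 (5 mol %), THF, rt → 45 °C; NaHCO3 work-up, Et3N-deactivated SiO2
Reagents that add atoms: none
Why: Deprotonation and β-elimination of 5 followed by lithium–chlorine exchange give acetylide 6, transmetalation to zinc lowers its basicity before the chromone is added, and Negishi coupling of alkoxyethynylzinc chlorides with aryl iodides under zerovalent palladium catalysis is an established route to aryl alkynyl ethers.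

**Step 5**
Reactants: 8 5,7-bis(benzyloxy)-8-(methoxyethynyl)-3-(4-methoxyphenyl)-4H-chromen-4-one, 9 methyl coumalate (methyl 2-oxo-2H-pyran-5-carboxylate)
Product: 11 methyl 3-[5,7-bis(benzyloxy)-3-(4-methoxyphenyl)-4-oxo-4H-chromen-8-yl]-4-methoxybenzoate, via bicyclic lactone cycloadduct 10 (not isolated)
Conditions: 9 (3 equiv), PhMe, 4 Å MS, 110 °C, sealed tube, argon
Reagents that add atoms: none
Why: This is an inverse-electron-demand Diels–Alder reaction in which the electron-rich ynol ether 8 adds across C3 and C6 of the electron-poor 2-pyranone 9, and the bridged lactone 10 then loses CO2 in a retro-[4+2] step, so ring B is aromatic without an oxidant. The closest known reaction type is the cycloaddition/decarboxylation of methyl coumalate with ketene acetals, enol ethers, ynamines and alkoxyalkynes, which gives para-substituted benzoates. Ring B is closed by intermolecular [4+2] cycloaddition, forming C2'–C3' and C4'–C5', and aromatisation removes the lactone bridge. No stereocentre remains, because the two bridgehead centres of 10 disappear with CO2. The step needs regioselectivity only: the aryl-bearing alkyne carbon (β to oxygen, the nucleophilic end) bonds to pyranone C6 (β to the 5-ester and terminus of the dienone, the most electrophilic site), which places the methoxy group para to the ester and ortho to the isoflavone. The methyl ynol ether has no β-hydrogen for retro-ene loss of an alkene and so should tolerate 110 °C, and dry, acid-free conditions guard it against hydration.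

**Step 6**
Reactants: 12 2,4,6-trihydroxyacetophenone
Product: 13 1-[2,4-bis(benzyloxy)-6-hydroxyphenyl]ethan-1-one
Conditions: BnBr (2.05 equiv), K2CO3 (2.2 equiv), DMF, rt
Reagents that add atoms: benzyl bromide, BrCc1ccccc1
Why: Williamson ether synthesis in which two equivalents of halide alkylate the 4-OH and one ortho OH, while the remaining ortho OH stays hydrogen-bonded to the acetyl group and unreactive.

**Step 7**
Reactants: 13 1-[2,4-bis(benzyloxy)-6-hydroxyphenyl]ethan-1-one, 11 methyl 3-[5,7-bis(benzyloxy)-3-(4-methoxyphenyl)-4-oxo-4H-chromen-8-yl]-4-methoxybenzoate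
Product: 15 1-[2,4-bis(benzyloxy)-6-hydroxyphenyl]-3-{3-[5,7-bis(benzyloxy)-3-(4-methoxyphenyl)-4-oxo-4H-chromen-8-yl]-4-methoxyphenyl}propane-1,3-dione, via dilithium enolate phenoxide 14 (not isolated)
Conditions: 13 (1.5 equiv), LiN(SiMe3)2 (3.3 equiv), THF, −78 → −10 °C; then 11, −78 °C → rt; 1 M HCl quench to pH 4
Reagents that add atoms: none
Why: Crossed Claisen condensation in which the dilithium enolate-phenoxide 14 is acylated on carbon by the methyl ester and formation of the β-diketonate drives the equilibrium, while low temperature, lithium counter-ions and the absence of hydroxide are meant to protect the isoflavone pyranone, whose C2 is deactivated by the two ring-A alkoxy donors.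

**Step 8**
Reactants: 15 the 1,3-diketone of step 7
Product: 16 5,7-bis(benzyloxy)-8-{5-[5,7-bis(benzyloxy)-4-oxo-4H-chromen-2-yl]-2-methoxyphenyl}-3-(4-methoxyphenyl)-4H-chromen-4-one
Conditions: p-TsOH·H2O (0.2 equiv), PhMe, 100 °C
Reagents that add atoms: none
Why: Acid-catalysed cyclodehydration (the closing step of the Baker–Venkataraman flavone synthesis), in which the free phenol adds to the distal aryl ketone and the hemiketal loses water to give the 4-pyranone, under conditions that benzyl ethers tolerate.

**Step 9**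
Reactants: 16 the tetrabenzyl ether of step 8
Product: 17 5,7-dihydroxy-8-[5-(5,7-dihydroxy-4-oxo-4H-chromen-2-yl)-2-methoxyphenyl]-3-(4-methoxyphenyl)-4H-chromen-4-one (target)
Conditions: BCl3 (12 equiv), C6HMe5 (15 equiv), CH2Cl2, −78 → −30 °C; MeOH quench
Reagents that add atoms: none
Why: Lewis-acid cleavage of the four aryl benzyl ethers by BCl3 with pentamethylbenzene as benzyl cation trap, which prevents C-benzylation of the phloroglucinol rings, while the two non-chelated aryl methyl ethers are not cleaved by BCl3 at low temperature.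

**Compound list**
1 | biochanin A | COc1ccc(-c2coc3cc(O)cc(O)c3c2=O)cc1 | starting material
2 | 5,7-bis(benzyloxy)-3-(4-methoxyphenyl)-4H-chromen-4-one | COc1ccc(-c2coc3cc(OCc4ccccc4)cc(OCc4ccccc4)c3c2=O)cc1 | intermediate
3 | 5,7-bis(benzyloxy)-8-iodo-3-(4-methoxyphenyl)-4H-chromen-4-one | COc1ccc(-c2coc3c(I)c(OCc4ccccc4)cc(OCc4ccccc4)c3c2=O)cc1 | intermediate
4 | trichloroethylene | ClC=C(Cl)Cl | starting material
5 | (E)-1,2-dichloro-1-methoxyethene | CO/C(Cl)=C\Cl | intermediate
6 | lithium methoxyacetylide (formed in the flask, not isolated) | COC#C[Li] | intermediate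
7 | methoxyethynylzinc chloride (formed in the flask, not isolated) | COC#C[Zn]Cl | intermediate
8 | 5,7-bis(benzyloxy)-8-(methoxyethynyl)-3-(4-methoxyphenyl)-4H-chromen-4-one | COC#Cc1c(OCc2ccccc2)cc(OCc2ccccc2)c2c(=O)c(-c3ccc(OC)cc3)coc12 | intermediate
9 | methyl coumalate (methyl 2-oxo-2H-pyran-5-carboxylate) | COC(=O)c1ccc(=O)oc1 | starting material
10 | methyl 7-[5,7-bis(benzyloxy)-3-(4-methoxyphenyl)-4-oxo-4H-chromen-8-yl]-8-methoxy-3-oxo-2-oxabicyclo[2.2.2]octa-5,7-diene-6-carboxylate (racemic, bridgehead configuration fixed by the bicycle, not isolated) | COC(=O)C1=CC2C(=O)OC1C(=C2OC)c1c(OCc2ccccc2)cc(OCc2ccccc2)c2c(=O)c(-c3ccc(OC)cc3)coc12 | intermediate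
11 | methyl 3-[5,7-bis(benzyloxy)-3-(4-methoxyphenyl)-4-oxo-4H-chromen-8-yl]-4-methoxybenzoate | COC(=O)c1ccc(OC)c(-c2c(OCc3ccccc3)cc(OCc3ccccc3)c3c(=O)c(-c4ccc(OC)cc4)coc23)c1 | intermediate
12 | 2,4,6-trihydroxyacetophenone | CC(=O)c1c(O)cc(O)cc1O | starting material
13 | 1-[2,4-bis(benzyloxy)-6-hydroxyphenyl]ethan-1-one | CC(=O)c1c(O)cc(OCc2ccccc2)cc1OCc1ccccc1 | intermediate
14 | dilithium enolate-phenoxide of 13 (formed in the flask, not isolated) | C=C(O[Li])c1c(O[Li])cc(OCc2ccccc2)cc1OCc1ccccc1 | intermediate
15 | 1-[2,4-bis(benzyloxy)-6-hydroxyphenyl]-3-{3-[5,7-bis(benzyloxy)-3-(4-methoxyphenyl)-4-oxo-4H-chromen-8-yl]-4-methoxyphenyl}propane-1,3-dione | COc1ccc(cc1-c1c(OCc2ccccc2)cc(OCc2ccccc2)c2c(=O)c(-c3ccc(OC)cc3)coc12)C(=O)CC(=O)c1c(O)cc(OCc2ccccc2)cc1OCc1ccccc1 | intermediate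
16 | 5,7-bis(benzyloxy)-8-{5-[5,7-bis(benzyloxy)-4-oxo-4H-chromen-2-yl]-2-methoxyphenyl}-3-(4-methoxyphenyl)-4H-chromen-4-one | COc1ccc(-c2coc3c(-c4cc(-c5cc(=O)c6c(OCc7ccccc7)cc(OCc7ccccc7)cc6o5)ccc4OC)c(OCc4ccccc4)cc(OCc4ccccc4)c3c2=O)cc1 | intermediate
17 | 5,7-dihydroxy-8-[5-(5,7-dihydroxy-4-oxo-4H-chromen-2-yl)-2-methoxyphenyl]-3-(4-methoxyphenyl)-4H-chromen-4-one | COc1ccc(-c2coc3c(-c4cc(-c5cc(=O)c6c(O)cc(O)cc6o5)ccc4OC)c(O)cc(O)c3c2=O)cc1 | target

**Step count**
Total steps: 9. Longest linear sequence: 7 steps (1, 2, 4, 5, 7, 8, 9).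

**Steps most likely to fail**

Step 5 (key cycloaddition). The cycloaddition may be slower than hydration or oligomerisation of the ynol ether, may be retarded by the two ortho substituents on C8, or the coumalate may self-condense on heating. Fallback: a cross-coupling that forms the biaryl bond directly, setting out from iodide 3 and returning at ester 11. Commercial methyl 3-iodo-4-methoxybenzoate (COC(=O)c1ccc(OC)c(I)c1) would be borylated with bis(pinacolato)diboron, Pd(dppf)Cl2 and KOAc in dioxane at 85 °C to methyl 4-methoxy-3-(4,4,5,5-tetramethyl-1,3,2-dioxaborolan-2-yl)benzoate F1. Suzuki–Miyaura coupling of F1 with 3 (Pd(OAc)2, SPhos, K3PO4, toluene/water, 80 °C) should then give 11.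

Step 7 (Claisen condensation). Conjugate addition of the enolate to C2 of the isoflavone, with opening of its pyranone ring, may compete with the slow acylation by the electron-rich benzoate. Fallback: an intramolecular acyl transfer, setting out from ester 11 and returning at diketone 15. Me3SnOH in 1,2-dichloroethane at 80 °C, with dilute HCl work-up, would give 3-[5,7-bis(benzyloxy)-3-(4-methoxyphenyl)-4-oxo-4H-chromen-8-yl]-4-methoxybenzoic acid F2. Oxalyl chloride with catalytic DMF in CH2Cl2 would convert it into the acid chloride, 3-[5,7-bis(benzyloxy)-3-(4-methoxyphenyl)-4-oxo-4H-chromen-8-yl]-4-methoxybenzoyl chloride F3. O-Acylation of acetophenone 13 (Et3N, catalytic DMAP, CH2Cl2) would give the aryl ester, 2-acetyl-3,5-bis(benzyloxy)phenyl 3-[5,7-bis(benzyloxy)-3-(4-methoxyphenyl)-4-oxo-4H-chromen-8-yl]-4-methoxybenzoate F4. Baker–Venkataraman rearrangement of F4 (LiN(SiMe3)2, THF, −78 → −20 °C) should then deliver 15 by fast intramolecular acyl transfer.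

Step 4 (Negishi coupling). The metalated ynol ether may form incompletely or decompose, may be protonated to volatile methoxyacetylene, or residual organolithium may add to the chromone. Fallback: a Stille coupling with an isolated, neutral reagent, setting out from 5 and 3 and returning at ynol ether 8. Ether 5 would be treated with n-BuLi (2.1 equiv, THF, −78 → −40 °C) and then Bu3SnCl, and the product distilled to give tributyl(methoxyethynyl)stannane F5. Coupling of F5 with 3 (Pd(PPh3)2Cl2, Et4NCl, DMF, 60 °C) should give 8 with no strong base present.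

**Further compounds**
F1 | step 5 | methyl 4-methoxy-3-(4,4,5,5-tetramethyl-1,3,2-dioxaborolan-2-yl)benzoate | COC(=O)c1ccc(OC)c(B2OC(C)(C)C(C)(C)O2)c1
F2 | step 7 | 3-[5,7-bis(benzyloxy)-3-(4-methoxyphenyl)-4-oxo-4H-chromen-8-yl]-4-methoxybenzoic acid | COc1ccc(cc1-c1c(OCc2ccccc2)cc(OCc2ccccc2)c2c(=O)c(-c3ccc(OC)cc3)coc12)C(O)=O
F3 | step 7 | 3-[5,7-bis(benzyloxy)-3-(4-methoxyphenyl)-4-oxo-4H-chromen-8-yl]-4-methoxybenzoyl chloride | COc1ccc(cc1-c1c(OCc2ccccc2)cc(OCc2ccccc2)c2c(=O)c(-c3ccc(OC)cc3)coc12)C(Cl)=O
F4 | step 7 | 2-acetyl-3,5-bis(benzyloxy)phenyl 3-[5,7-bis(benzyloxy)-3-(4-methoxyphenyl)-4-oxo-4H-chromen-8-yl]-4-methoxybenzoate | COc1ccc(cc1-c1c(OCc2ccccc2)cc(OCc2ccccc2)c2c(=O)c(-c3ccc(OC)cc3)coc12)C(=O)Oc1cc(OCc2ccccc2)cc(OCc2ccccc2)c1C(C)=O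
F5 | step 4 | tributyl(methoxyethynyl)stannane | CCCC[Sn](CCCC)(CCCC)C#COC
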